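## Retrosynthetic overview

1. Stevensine is an isomer of the alkyne analogue of oroidin. The azepinone is opened by a retro 7-endo-dig hydroarylation (pyrrole C3–H across a heteroaryl alkyne), so no redox step is needed.
2. The 2-aminoimidazole of that alkyne is opened to a propargylic guanidino dimethyl acetal. Both closures run in one acid operation.
3. The guanidino acetal comes from a propargylic alcohol (Mitsunobu with bis-Boc-guanidine), made by adding a terminal alkyne to dimethoxyacetaldehyde.
4. The alkyne is the N-propargyl amide from 4,5-dibromo-2-(trichloroacetyl)pyrrole and propargylamine.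
5. Ring order: pyrrole (purchased with both bromines), then imidazole, then azepinone, the last two in the same flask.

Assumption: stevensine has no stereocentre and its only non-aromatic C=C lies in the seven-membered ring, so there is no enantiomer to select. The acyclic intermediates that carry one carbon stereocentre are used as racemates, and that centre is erased in the last step.

## Route

Step 1
Reactants: 1 4,5-dibromo-2-(trichloroacetyl)-1H-pyrrole; 2 propargylamine
Product: 3 4,5-dibromo-N-(prop-2-yn-1-yl)-1H-pyrrole-2-carboxamide
Conditions: 2 (1.2 equiv), MeCN, 23 °C, 12 h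
Reagents that add atoms: none
Why: Haloform-type acyl substitution, in which the trichloromethyl ketone acts as an activated acyl donor toward the primary amine without touching the pyrrole N–H or the bromines.

Step 2
Reactants: 3 4,5-dibromo-N-(prop-2-yn-1-yl)-1H-pyrrole-2-carboxamide; 4 2,2-dimethoxyacetaldehyde
Product: 5 4,5-dibromo-N-(4-hydroxy-5,5-dimethoxypent-2-yn-1-yl)-1H-pyrrole-2-carboxamide (racemic)
Conditions: Zn(OTf)2 (2.2 equiv), Et3N (3 equiv), anhydrous 4 (2 equiv, dried from the commercial aqueous solution), toluene/THF, 23 to 50 °C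
Reagents that add atoms: none
Why: Carreira-type zinc acetylide addition, in which Zn(OTf)2/Et3N metalates only the terminal alkyne C–H, tolerates the N–H groups and C–Br bonds, and adds to the non-enolisable aldehyde; the new carbinol centre is racemic and is erased in step 4.

Step 3
Reactants: 5 4,5-dibromo-N-(4-hydroxy-5,5-dimethoxypent-2-yn-1-yl)-1H-pyrrole-2-carboxamide (racemic); 6 1,3-bis(tert-butoxycarbonyl)guanidine
Product: 7 tert-butyl N-[N'-(tert-butoxycarbonyl)carbamimidoyl]-N-[5-[(4,5-dibromo-1H-pyrrole-2-carbonyl)amino]-1,1-dimethoxypent-3-yn-2-yl]carbamate (racemic)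
Conditions: 6 (3 equiv), PPh3 (1.5 equiv), DIAD (1.5 equiv), THF, 0 to 23 °C
Reagents that add atoms: none
Why: Mitsunobu N-alkylation, in which the Boc-flanked N–H of 6 is the pronucleophile and displaces the activated propargylic oxyphosphonium in an SN2 sense (inversion, irrelevant for a racemate), the excess of 6 outcompeting the pyrrole N–H.

Step 4
Reactants: 7 tert-butyl N-[N'-(tert-butoxycarbonyl)carbamimidoyl]-N-[5-[(4,5-dibromo-1H-pyrrole-2-carbonyl)amino]-1,1-dimethoxypent-3-yn-2-yl]carbamate (racemic)
Product: 10 stevensine, via guanidine acetal 8 (not isolated), via alkynyl aminoimidazole 9 (not isolated)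
Conditions: MeSO3H (neat, 0.02 M, N2 sweep), 23 °C, 3 h, then 60 °C, 12 h; ice, aq. NH3 to pH 9
Reagents that add atoms: none
Why: Proposed new method: MeSO3H removes both Boc groups and ionises the acetal, the guanidine closes onto the oxocarbenium ion and loses methanol and a proton to give the aromatic 2-aminoimidazole 9 (the classical guanidino-acetal cyclisation), and in the same medium the alkyne is protonated at the carbon remote from the heterocycle to give a vinyl cation stabilised by the aminoimidazole as an azafulvenium-type ion, which the only free pyrrole carbon (C3) captures in a 7-endo-dig Friedel–Crafts closure, reversible capture by mesylate or the amide oxygen draining back to the same cation; the closest known reactions are Brønsted-acid intramolecular hydroarylation of aryl alkynes, methanesulfonic-acid Friedel–Crafts chemistry of 2-aminoimidazole-stabilised cations with bromopyrrole carboxamides, and platinum- or gold-catalysed 7-endo-dig cyclisation of N-propargyl pyrrole-2-carboxamides to pyrrolo[2,3-c]azepin-8-ones; the racemic centre of 7 becomes imidazole C4 and no stereocentre remains.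

## Compound list

1 | 2,2,2-trichloro-1-(4,5-dibromo-1H-pyrrol-2-yl)ethan-1-one | O=C(c1cc(Br)c(Br)[nH]1)C(Cl)(Cl)Cl | starting material
2 | prop-2-yn-1-amine (propargylamine) | NCC#C | starting material
3 | 4,5-dibromo-N-(prop-2-yn-1-yl)-1H-pyrrole-2-carboxamide | C#CCNC(=O)c1cc(Br)c(Br)[nH]1 | intermediate
4 | 2,2-dimethoxyacetaldehyde | COC(OC)C=O | starting material
5 | 4,5-dibromo-N-(4-hydroxy-5,5-dimethoxypent-2-yn-1-yl)-1H-pyrrole-2-carboxamide (racemic) | COC(OC)C(O)C#CCNC(=O)c1cc(Br)c(Br)[nH]1 | intermediate
6 | 1,3-bis(tert-butoxycarbonyl)guanidine | CC(C)(C)OC(=O)NC(=N)NC(=O)OC(C)(C)C | starting material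
7 | tert-butyl N-[N'-(tert-butoxycarbonyl)carbamimidoyl]-N-[5-[(4,5-dibromo-1H-pyrrole-2-carbonyl)amino]-1,1-dimethoxypent-3-yn-2-yl]carbamate (racemic) | COC(OC)C(C#CCNC(=O)c1cc(Br)c(Br)[nH]1)N(C(=O)OC(C)(C)C)C(=N)NC(=O)OC(C)(C)C | intermediate
8 | 4,5-dibromo-N-(4-carbamimidamido-5,5-dimethoxypent-2-yn-1-yl)-1H-pyrrole-2-carboxamide (racemic; not isolated, present as its methanesulfonate) | COC(OC)C(NC(=N)N)C#CCNC(=O)c1cc(Br)c(Br)[nH]1 | intermediate
9 | N-[3-(2-amino-1H-imidazol-4-yl)prop-2-yn-1-yl]-4,5-dibromo-1H-pyrrole-2-carboxamide (not isolated) | Nc1ncc(C#CCNC(=O)c2cc(Br)c(Br)[nH]2)[nH]1 | intermediate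
10 | stevensine, 4-(2-amino-1H-imidazol-4-yl)-2,3-dibromo-6,7-dihydropyrrolo[2,3-c]azepin-8(1H)-one (no stereocentre) | Nc1ncc(C2=CCNC(=O)c3[nH]c(Br)c(Br)c32)[nH]1 | target

## Step count and risk

Total step count: 4. Longest linear sequence: 4 (1 to 3 to 5 to 7 to 10).

**Step 4 (most likely to fail).** The alkyne sits on a protonated aminoimidazole and may resist protonation at 60 °C. It may also be captured at the wrong carbon (6-exo) or by a second molecule. Fallback: set out from 7 and separate the two closures. 6 M aq. HCl/THF at 23 °C removes the Boc groups and closes only the imidazole, giving 9, isolated as its hydrochloride. The azepinone is then closed by carbophilic metal activation of the alkyne instead of protonation: PtCl4 (10 mol %) in CF3CO2H/1,2-dichloroethane at 70 °C, with the aminoimidazole kept protonated so that it cannot bind platinum. This arrives at 10. It makes no compound beyond the list (none F0).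

**Step 3.** SN2 displacement next to an acetal by a bulky, weakly nucleophilic guanidine may be slow, and the pyrrole N–H may compete as pronucleophile. Fallback: set out from 5 and bring in the nitrogen as azide. Diphenylphosphoryl azide/DBU (toluene/THF, 0 to 40 °C) gives the azide N-(4-azido-5,5-dimethoxypent-2-yn-1-yl)-4,5-dibromo-1H-pyrrole-2-carboxamide F1. Staudinger reduction (PPh3, THF/H2O, 50 °C) gives the amine N-(4-amino-5,5-dimethoxypent-2-yn-1-yl)-4,5-dibromo-1H-pyrrole-2-carboxamide F2. Guanylation with 1H-pyrazole-1-carboxamidine hydrochloride (iPr2NEt, DMF, 40 °C) gives 8 as its hydrochloride, which is isolated here and enters step 4 in place of 7.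

**Step 2.** The acidic pyrrole and amide N–H groups may sequester zinc, and 3 is poorly soluble in toluene, so the acetylide addition may stall. Fallback: set out from 3 and reverse the way the alkynyl metal is made. N-iodosuccinimide with AgNO3 (10 mol %) in acetone at 23 °C gives the iodoalkyne 4,5-dibromo-N-(3-iodoprop-2-yn-1-yl)-1H-pyrrole-2-carboxamide F3. CrCl2 (4 equiv) in DMF at 23 °C, without a nickel co-catalyst so that the pyrrole C–Br bonds stay intact, inserts into the C–I bond, and the alkynylchromium species adds to 4 (Nozaki–Hiyama–Kishi/Takai alkynylation). This returns to 5.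

## Further compounds

F1 | step 3 | N-(4-azido-5,5-dimethoxypent-2-yn-1-yl)-4,5-dibromo-1H-pyrrole-2-carboxamide (racemic) | COC(OC)C(N=[N+]=[N-])C#CCNC(=O)c1cc(Br)c(Br)[nH]1
F2 | step 3 | N-(4-amino-5,5-dimethoxypent-2-yn-1-yl)-4,5-dibromo-1H-pyrrole-2-carboxamide (racemic) | COC(OC)C(N)C#CCNC(=O)c1cc(Br)c(Br)[nH]1
F3 | step 2 | 4,5-dibromo-N-(3-iodoprop-2-yn-1-yl)-1H-pyrrole-2-carboxamide | IC#CCNC(=O)c1cc(Br)c(Br)[nH]1
F0 | step 4 | none | none
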